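**Assumption:** the target has no stereocentre, and its only ring alkene is the necessarily cis C3=C4 of the chromene. It is therefore achiral and needs no enantiocontrol.

## Retrosynthetic overview
1. Ficucaricone C ⇒ 5-O-methyl-4'-O-prenylalpinumisoflavone. The benzil is C4–C3 of an isoflavone whose C2 is excised as formate, and the pyranone oxygen masks the one A-ring phenol that must stay free.
2. ⇒ alpinumisoflavone, by two O-alkylations ordered by acidity (4'-OH first, then the chelated 5-OH).
3. ⇒ genistein + prenal. C6 aldol addition and dehydration give an ortho-quinone methide, which closes onto O7 by oxa-6π electrocyclisation. This is the same ring closure as wighteone → alpinumisoflavone in the plant.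
4. Ring order: rings A, B and the sacrificial ring C come with genistein. The dimethylpyran is the only ring formed (step 1), and ring C is opened in the last step.

## Route

Step 1
Reactants: 1 genistein; 2 3-methylbut-2-enal (prenal)
Product: 4 alpinumisoflavone, via ortho-quinone methide 3 (not isolated)
Conditions: Ca(OH)2 (2 equiv), 2 (2.5 equiv), MeOH, rt, 48 h, Ar, dark; 1 M HCl quench; chromatography
Reagents that add atoms: none
Why: A calcium-phenoxide aldol (Knoevenagel-type) addition of unprotected genistein to prenal and loss of water give 3, which closes by oxa-6π electrocyclisation; C6 is favoured because it is ortho to both metal-bearing oxygens (O5, O7) and is the usual site of base-mediated C-alkylation of 5,7-dihydroxyisoflavones, closure goes to O7 because O5 stays locked in its chelate with the C4 carbonyl, the isolated 4'-phenol ring is too weak a carbon nucleophile to react, and no stereocentre is created.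

Step 2
Reactants: 4 alpinumisoflavone; 5 prenyl bromide (1-bromo-3-methylbut-2-ene)
Product: 7 isoflavone diether (5-O-methyl-4'-O-prenylalpinumisoflavone), via 4'-O-prenylalpinumisoflavone 6 (not isolated)
Conditions: K2CO3 (4 equiv), 5 (1.05 equiv), DMF, rt, 4 h; then MeI (5 equiv), 40 °C, sealed, 24 h
Reagents that add atoms: methyl iodide, CI
Why: These are two Williamson etherifications ordered by acidity: carbonate at rt ionises only the free 4'-OH (O7 is already in the pyran ring and 5-OH is hydrogen-bonded to C4=O), so one equivalent of 5 gives 6 by SN2, and excess MeI with warming then alkylates the remaining chelated 5-OH, while the chromene, prenyl ether and pyranone are inert to anhydrous carbonate.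

Step 3
Reactants: 7 isoflavone diether
Product: 9 ficucaricone C, via deoxybenzoin 8 (not isolated)
Conditions: (i) KOH (4 equiv), DMSO–H2O 10:1, 60 °C, N2, 2 h; (ii) AcOH (3 equiv), DABCO (0.3 equiv), air sparge, 90 °C, 12 h; dil. HCl work-up
Reagents that add atoms: dioxygen (air), O=O
Why: Proposed new method: stage (i) is the classical alkaline degradation of an isoflavone (hydroxide adds to C2, retro-oxa-Michael ring opening, then retro-Claisen loss of formate, fast here because 7 has no free phenol) and stage (ii) is the known DABCO-catalysed aerobic oxidation of deoxybenzoins to benzils (enolate + O2 → α-hydroperoxide → Kornblum–DeLaMare-type dehydration), so only the one-flask telescoping and the free ortho-phenol are new; buffering with AcOH before air is admitted removes the hydroxide that would cause benzilic rearrangement or C–C cleavage, and triplet O2 with a tertiary amine leaves the chromene and prenyl alkenes untouched, unlike SeO2, ozone or halogen oxidants.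

## Compound list
1 | genistein, 5,7-dihydroxy-3-(4-hydroxyphenyl)-4H-chromen-4-one | O=c1c(-c2ccc(O)cc2)coc2cc(O)cc(O)c12 | starting material
2 | 3-methylbut-2-enal (prenal) | CC(C)=CC=O | starting material
3 | (Z)-ortho-quinone methide, 5-hydroxy-3-(4-hydroxyphenyl)-6-(3-methylbut-2-enylidene)chromene-4,7(6H)-dione | O=C1C=C2OC=C(c3ccc(O)cc3)C(=O)C2=C(O)/C1=C/C=C(C)C | intermediate (not isolated)
4 | alpinumisoflavone, 5-hydroxy-7-(4-hydroxyphenyl)-2,2-dimethyl-2H,6H-pyrano[3,2-g]chromen-6-one | O=c1c(-c2ccc(O)cc2)coc2cc3OC(C)(C)C=Cc3c(O)c12 | intermediate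
5 | prenyl bromide, 1-bromo-3-methylbut-2-ene | CC(C)=CCBr | starting material
6 | 4'-O-prenylalpinumisoflavone | O=c1c(-c2ccc(OCC=C(C)C)cc2)coc2cc3OC(C)(C)C=Cc3c(O)c12 | intermediate (not isolated)
7 | 5-O-methyl-4'-O-prenylalpinumisoflavone | COc1c2C=CC(C)(C)Oc2cc2occ(-c3ccc(OCC=C(C)C)cc3)c(=O)c12 | intermediate
8 | 1-(7-hydroxy-5-methoxy-2,2-dimethyl-2H-chromen-6-yl)-2-[4-(3-methylbut-2-enyloxy)phenyl]ethan-1-one | COc1c2C=CC(C)(C)Oc2cc(O)c1C(=O)Cc1ccc(OCC=C(C)C)cc1 | intermediate (not isolated)
9 | ficucaricone C, 1-(7-hydroxy-5-methoxy-2,2-dimethyl-2H-chromen-6-yl)-2-[4-(3-methylbut-2-enyloxy)phenyl]ethane-1,2-dione (achiral) | COc1c2c(cc(O)c1C(=O)C(=O)c1ccc(OCC=C(C)C)cc1)OC(C)(C)C=C2 | target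

**Total step count:** 3. **Longest linear sequence:** 3, from genistein.

## Steps most likely to fail

**Step 1.** The risks are C6 versus C8 attack, which would give the angular isomer, and a modest yield on the unprotected triphenol. The fallback sets out from 1 and comes back at 4. It separates C–C bond formation from ring closure. Compound 1 is C-prenylated with 5 under NaOMe/MeOH (nuclear prenylation, C6 major) to give wighteone F1. The 8-prenyl and O-prenyl isomers are removed by chromatography at this stage. F1 is then dehydrogenated with DDQ in refluxing benzene. Hydride abstraction from the benzylic CH2 generates the same quinone methide 3, which closes onto O7 to give 4.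

**Step 3.** The risks are slow oxidation of the free ortho-hydroxy ketone, over-oxidation to the two acids, and benzilic-type rearrangement. The fallback sets out from 7 and comes back at 9. It puts the first oxygen on C3 before the ring is opened. Weitz–Scheffer epoxidation (30% H2O2, cat. NaOH, acetone–MeOH, 0 °C) attacks only the electron-poor C2=C3 bond and gives the racemic cis-fused 2,3-epoxyisoflavanone F2. Dilute NaOH in THF–H2O under N2 opens the acetal-type C2, and the resulting α-hydroxy-α-formyl ketone loses formate to give the racemic benzoin F3. The easy benzoin-to-benzil oxidation (10 mol % Cu(OAc)2, air, MeOH–pyridine, rt) then gives 9.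

**Step 2.** The risks are scrambled ethers in the one-pot procedure and a chelated, peri-hindered 5-OH that resists methylation. The fallback sets out from 4 and comes back at 7. It uses a protecting group so that irreversible deprotonation can be applied. TIPSCl and imidazole in DMF silylate only the 4'-OH to give 4'-O-TIPS-alpinumisoflavone F4. NaH and MeI in DMF (0 °C to rt) break the chelate and give the 5-O-methyl silyl ether F5. TBAF in THF frees 5-O-methylalpinumisoflavone F6. Its only phenol is then prenylated with 5 (K2CO3, acetone, reflux) to give 7.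

## Further compounds
F1 | step 1 | wighteone (6-prenylgenistein) | O=c1c(-c2ccc(O)cc2)coc2cc(O)c(CC=C(C)C)c(O)c12
F2 | step 3 | 2,3-epoxyisoflavanone of 7 (racemic, cis-fused; one enantiomer drawn) | COc1c2C=CC(C)(C)Oc2cc2O[C@H]3O[C@@]3(c4ccc(OCC=C(C)C)cc4)C(=O)c12
F3 | step 3 | 2-hydroxy-1-(7-hydroxy-5-methoxy-2,2-dimethyl-2H-chromen-6-yl)-2-[4-(3-methylbut-2-enyloxy)phenyl]ethan-1-one (racemic benzoin) | COc1c2C=CC(C)(C)Oc2cc(O)c1C(=O)C(O)c1ccc(OCC=C(C)C)cc1
F4 | step 2 | 4'-O-TIPS-alpinumisoflavone | O=c1c(-c2ccc(O[Si](C(C)C)(C(C)C)C(C)C)cc2)coc2cc3OC(C)(C)C=Cc3c(O)c12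
F5 | step 2 | 5-O-methyl-4'-O-TIPS-alpinumisoflavone | COc1c2C=CC(C)(C)Oc2cc2occ(-c3ccc(O[Si](C(C)C)(C(C)C)C(C)C)cc3)c(=O)c12
F6 | step 2 | 5-O-methylalpinumisoflavone | COc1c2C=CC(C)(C)Oc2cc2occ(-c3ccc(O)cc3)c(=O)c12
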